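In a one-step world substrate has a single exit, and alder would climb towards 100 %. Yet at 50.0 h alder stood at 79.6 % and elm, with more capture agent at the same loading, at 75.1 %.

| flask | substrate | coupling partner | capture agent | free catalyst | remark | time |
|---|---|---|---|---|---|---|
| alder | 0.050 M | 2.5 equiv | 0.0075 M | 0.2 mol% | run made earlier |  |
| elm | 0.050 M | 2.5 equiv | 0.011 M | 0.2 mol% | run made earlier |  |
| larch | 0.050 M | 2.5 equiv | 0.015 M | 0.1 mol% | run made earlier |  |
| red | 0.050 M | 2.50 equiv | 0.0150 M | 0.2 mol% |  | 2.0 d |
| blue | 0.050 M | 2.50 equiv | 0.0150 M | 0.2 mol% |  | 1.2 d |

- alder (time / h: product / %): 3.00: 2.9; 10.0: 21.3; 15.0: 34.7; 25.0: 56.5; 40.0: 74.2; 50.0: 79.6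
- elm (time / h: product / %): 4.00: 5.1; 6.00: 9.8; 10.0: 20.2; 20.0: 44.6; 30.0: 60.3; 50.0: 75.1
- larch (time / h: product / %): 4.00: 1.6; 12.0: 8.7; 20.0: 17.1; 30.0: 27.3; 50.0: 45.4

(standard deviation of a reading: 0.5 percentage points)



- the flask that ends with the higher amount of product, in percent of the substrate charged, or "neither" when 2 percentage points or less lies between them (red / blue / neither)
- final product, as a percentage of the substrate charged, in red
- final product, as a percentage of the substrate charged, in blue

So I kept a ledger for the substrate, the limiting reagent, with the coupling partner at 2.50 equiv. It has three entries: product, capture, and unfinished.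

I assumed that at any moment product grows with catalyst and capture with capture agent. The split then follows the capture ratio, capture agent charged per catalyst charged: 150 in red and blue, 75.0 in alder, 110 in elm, 300 in larch. It drifts down as capture agent is spent, so I compared flasks only at equal catalyst-hours, loading times time.

Alder at 25.0 h and larch at 50.0 h had equal catalyst-hours, yet alder held 56.5 % and larch 45.4 %.

Between alder and elm at 50.0 h, each unit of ratio cost 0.13 percentage points. Red's 2.0 d is close to that time, so I entered 70.0 % for red. That leaves 30.0 % for capture and unfinished together, and capture, taken mole for mole, has room for up to 30.0 %, so my ledger does not say how red's remainder divides.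

For blue I started from elm at 30.0 h, took the toll from the alder–larch pair, and stepped back along elm's slope to 1.2 d, which gave 56.4 %. Of blue's remainder, 43.6 %, capture has room for up to 30.0 %, so in my reckoning at least 14 points stays unfinished, and red leads blue by 14 points.

The forecast gave 67 % for red and 52 % for blue, in its words “Red ends higher.”

The flasks gave 69.4 % in red and 55.0 % in blue, so red ended higher.

    substrate + free catalyst ⇌ free catalyst + open intermediate (K = 5.70, k = 13.6 M⁻¹ min⁻¹)
    free catalyst + open intermediate ⇌ catalyst intermediate (K = 9.38 M⁻¹, k = 28.3 M⁻¹ min⁻¹)
    coupling partner + catalyst intermediate → free catalyst + product (k = 49.2 M⁻¹ min⁻¹)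
    open intermediate + capture agent → trapped intermediate (k = 0.0723 M⁻¹ min⁻¹)

The neighbour flask is blue with 0.5 mol% of free catalyst, the time held. Its capture ratio is 60.0, below alder's, and its catalyst-hours exceed those of alder's last reading. Running the toll outward from alder gave 81.5 %. The flask held 83.0 % of product, 15.1 % as trapped intermediate, 1.08 % as open intermediate and 0.84 % as substrate, with 50 % of its capture agent still unused.

(The runs are calculated from invented constants, noise included.)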